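At 5.0 min the east run has turned 44.0 % of its Xa into Xp and the south-east run 41.7 % of its own, although the east run holds half the Xa. Two shares so close suggest reckoning with the share of Xa, not its amount.

| flask | Xa | Xb | Xc | time |
|---|---|---|---|---|
| south-east | 1.00 M | 0.800 M | 0.0300 M |  |
| north-west | 0.400 M | 0.200 M | 0.0300 M |  |
| east | 0.500 M | 0.800 M | 0.0300 M |  |
| north | 1.00 M | 0.800 M | 0.0600 M |  |
| west | 0.290 M | 0.800 M | 0.0300 M | 15 min |

| run | time / min | [Xp] / M |
|---|---|---|
| south-east run | 2.5 | 0.206 |
| south-east run | 5.0 | 0.417 |
| south-east run | 7.5 | 0.590 |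
| south-east run | 10 | 0.702 |
| south-east run | 12 | 0.749 |
| south-east run | 15 | 0.781 |
| north-west run | 2.5 | 0.070 |
| north-west run | 5.0 | 0.127 |
| north-west run | 7.5 | 0.170 |
| north-west run | 10 | 0.181 |
| north-west run | 12 | 0.192 |
| north-west run | 15 | 0.192 |
| east run | 2.5 | 0.102 |
| east run | 5.0 | 0.220 |
| east run | 7.5 | 0.300 |
| east run | 10 | 0.367 |
| east run | 12 | 0.403 |
| east run | 15 | 0.448 |
| north run | 2.5 | 0.374 |
| north run | 5.0 | 0.638 |
| north run | 7.5 | 0.767 |
| north run | 10 | 0.788 |
| north run | 12 | 0.800 |
| north run | 15 | 0.791 |

(scatter of a reading: 0.005 M)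

* the power of [Xc] that the first rate follows, about the charge of the south-east run; measure it at two percent of Xa made into Xp
* the power of [Xa] that the first rate follows, about the charge of the south-east run; measure it at two percent of Xa made into Xp (one fixed amount of Xp, the same in the runs compared)
* the north-west run starts with 0.600 M less of Xa and of Xb than the south-east run, and with no Xp. Compared where both hold the same amount of Xa, once fifteen percent of what the north-west run was charged with has turned into Xp, is the north-west run faster, slower or alike (within a tenth)?
* Xp in the west run at 15 min, as a share of the Xa charged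

- Overall: Xa + Xb -> Xp, with Xc as catalyst.
- Constant volume, constant temperature.
- The analysis sees a species whether free or bound.
- An order is taken over about fifteen percent of the charge, up and down.

Turn Xc first. By hand, twice the catalyst gives a rate ratio of 2. Over the first 2.5 min the north run makes 0.374 M and the south-east run 0.206 M. Both readings cover the same minutes, so time drops out of their ratio, and the power follows as a mean over those minutes:

power in c(Xc) = ln(1.82) / ln(2) = 0.860

Turn c(Xa) next. By hand, a first power gives 0.5 for the halved charge. In the first 2.5 min the east run makes 0.102 M against the 0.206 M of the south-east run, a ratio of 0.495, or a power of 1.01 across that wide span. Yet the east run makes 0.118 M between 2.5 min and 5.0 min, more than in its first interval, although its Xa has fallen to 0.398 M. My reckoning therefore puts the narrow-step power below the span value.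

Then lower Xa and Xb together. By hand, a rate that follows c(Xa) and c(Xb) alone gives a ratio of 1 at matched amounts. The north-west run averages 0.0254 M min⁻¹ over its first 5.0 min, while its Xa falls from 0.400 M to 0.273 M. The south-east run averages 0.0448 M min⁻¹ between 7.5 min and 10 min, while its Xa falls from 0.410 M to 0.298 M. So my reckoning has the north-west run slower, at a ratio of 0.567.

For the west run, take the east run at 5.0 min, where 0.280 M of its Xa is unturned:

κ = ln(0.500 M / 0.280 M) / 5.0 min = 0.116 min⁻¹

This share constant κ, the logarithm of (Xa charged over Xa unturned) divided by the time, is the steady fractional loss per minute that reaches that share by that time.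

The east run's κ is not steady: 0.0913 min⁻¹ at 2.5 min and 0.151 min⁻¹ at 15 min. Xa is the limiting reagent in the west run (0.290 M against 0.800 M of Xb), so its Xp stays under 0.290 M. The east run has passed that level by 7.5 min, with 0.300 M, so the value at 5.0 min, with 0.220 M of Xp, is the one I carry over:

share at 15 min = 1 − exp(−0.116 min⁻¹ × 15 min) = 82.4 %

The forecast gives 0.8 (0.6 to 1.05) for Xc, 0.8 (0.55 to 1.05) for Xa, slower for the north-west run, and 86 % (78 % to 92 %) for the west run, above my figure. Its ground reads: “West should resemble east”.

The west run gives 79.6 % at 15 min, 6.4 percentage points below the forecast; the powers are 0.90 in Xc and 0.16 in Xa, and the north-west run is slower.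

    Xc + Xa → Xc.Xa (14.88 M⁻¹ min⁻¹)
    Xc.Xa + Xb → Xp + Xc (26.16 M⁻¹ min⁻¹)
    Xa + Xb + Xp → 2 Xp (1.764 M⁻² min⁻¹)
    Xa + Xb ⇌ Xa.Xb, settled at all times (7.930 M⁻¹)

In this scheme Xp speeds its own formation through a step with constant 1.76 M⁻² min⁻¹. Reckoned from the west run's share, κ is 0.106 min⁻¹, below the 0.116 min⁻¹ of the east run at 5.0 min and above the 0.0913 min⁻¹ of the east run at 2.5 min.

The readings are simulated for substances that don't exist, noise included.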